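## Retrosynthetic overview

1. The last C–C bond (C3'–allyl) comes from an aromatic Claisen rearrangement ([3,3]) of the 4'-O-allyl ether 25; the O-allyl group doubles as the phenol protection until then.
2. The biaryl bond comes from a Suzuki coupling (aryl chloride + 4-allyloxyphenylboronic acid), the 5-allyl group from a Stille coupling on the para-bromide, and the tertiary alkyl aryl ether from O-arylation of a tertiary alkoxide with a diaryliodonium salt.
3. The side chain is made from isopropenyl by ozonolysis to acetyl, thermodynamic C7 epimerisation (axial to equatorial) and MeMgBr addition.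
4. The decalin: ring B is the (S)-carvone ring; ring A comes from Robinson annulation with methyl vinyl ketone; the trans fusion from Li/NH3; the C2 carbinol from equatorial methyl addition.
5. Ring order: ring B (bought) → ring A (Robinson) → aryl ring 1 attached (C–O) → aryl ring 2 attached (Suzuki) → Claisen.

Assumption: compounds 1, 3, 11, 12, 22 and 24 are purchased; decalin positions are numbered as in decahydronaphthalene (C2 ether carbon, C4a angular-methyl carbon, C7 side-chain carbon, C8a ring-fusion CH), and β means the face of the angular methyl group.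

## Route

Step 1
Reactants: 1 (S)-(+)-carvone
Product: 2 (2S,5S)-dihydrocarvone (trans major; some C2 epimer, inconsequential)
Conditions: Zn dust (5 equiv), KOH, MeOH/H2O 2:1, reflux, 4 h
Reagents that add atoms: none
Why: Dissolving-metal conjugate reduction of the enone C=C only; the bought C5 stereocentre is untouched and C2 is enolised in the next step.

Step 2
Reactants: 2 (2S,5S)-dihydrocarvone; 3 methyl vinyl ketone
Product: 6 (4aS,7S)-4a-methyl-7-(prop-1-en-2-yl)-4,4a,5,6,7,8-hexahydronaphthalen-2(3H)-one, via Michael diketone 4 (not isolated), via cis-ketol 5 (not isolated)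
Conditions: MVK (1.2 equiv), KOH (0.1 equiv), EtOH, −10 → 0 °C, 8 h; then KOH (1.5 equiv), EtOH, 70 °C, 2 h; chromatography
Reagents that add atoms: methyl vinyl ketone 3 (C=CC(C)=O)
Why: Robinson annulation (Michael addition, intramolecular aldol, E1cB dehydration) in which the more substituted enolate attacks MVK axially on a chair with equatorial isopropenyl, so the new chain is cis and the angular methyl trans to the isopropenyl group (expected about 4:1, minor isomer removed).

Step 3
Reactants: 6 enone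
Product: 8 (4aS,7S,8aS)-4a-methyl-7-(prop-1-en-2-yl)octahydronaphthalen-2(1H)-one (trans-fused; isopropenyl axial), via lithium enolate 7 (not isolated)
Conditions: Li (4 equiv), NH3(l)/THF, t-BuOH (1 equiv), −78 °C, 30 min; solid NH4Cl
Reagents that add atoms: none
Why: Birch-type dissolving-metal reduction of the enone, where axial protonation of the β-carbanion anti to the angular methyl gives the trans ring fusion (C8a) and the isolated alkene is not reduced.

Step 4
Reactants: 8 trans-decalone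
Product: 10 (2R,4aS,7S,8aS)-2,4a-dimethyl-7-(prop-1-en-2-yl)decahydronaphthalen-2-ol (OH axial/α; 2-Me equatorial/β), via chloromagnesium alkoxide 9 (not isolated)
Conditions: MeMgCl (4 equiv), FeCl3 (1.1 equiv), LiCl (2.2 equiv), THF, −30 → −20 °C; aq. NH4Cl
Reagents that add atoms: methylmagnesium chloride (C[Mg]Cl)
Why: 1,2-Addition of a bulky Grignard-derived methyl ferrate, which attacks the locked trans-decalin-2-one equatorially, as with 3-keto-5α-steroids, giving equatorial methyl and axial OH at C2.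

Step 5
Reactants: 11 4-bromo-2-chloro-1-iodobenzene; 12 1,3,5-trimethoxybenzene
Product: 14 (4-bromo-2-chlorophenyl)(2,4,6-trimethoxyphenyl)iodonium tosylate, via hydroxy(tosyloxy)iodoarene 13 (not isolated)
Conditions: mCPBA (1.1 equiv), TsOH·H2O (1.1 equiv), MeCN, 77 °C, 1 h; then 12 (1.05 equiv), 77 °C → rt; Et2O trituration
Reagents that add atoms: p-toluenesulfonic acid monohydrate (Cc1ccc(cc1)S(O)(=O)=O.O); 1,3,5-trimethoxybenzene 12 (COc1cc(OC)cc(OC)c1)
Why: One-pot oxidation of the aryl iodide to a Koser-type iodine(III) tosylate followed by electrophilic aromatic substitution on the electron-rich arene gives the unsymmetrical diaryliodonium salt.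

Step 6
Reactants: 10 tertiary alcohol; 14 iodonium tosylate
Product: 16 (2R,4aS,7S,8aS)-2-(4-bromo-2-chlorophenoxy)-2,4a-dimethyl-7-(prop-1-en-2-yl)decahydronaphthalene, via sodium alkoxide 15 (not isolated)
Conditions: NaH (1.5 equiv), TBME, 50 °C, 1 h; then 14 (1.3 equiv), rt → 50 °C, 6 h
Reagents that add atoms: (4-bromo-2-chlorophenyl)(2,4,6-trimethoxyphenyl)iodonium tosylate 14 (COc1cc(OC)c([I+]c2ccc(Br)cc2Cl)c(OC)c1.Cc1ccc(cc1)S(=O)(=O)[O-])
Why: Metal-free O-arylation of a tertiary alkoxide by ligand coupling at iodine(III), in which the electron-poorer ortho-substituted aryl is transferred, the trimethoxyphenyl group is a dummy, and the carbinol C–O bond is untouched so C2 is retained.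

Step 7
Reactants: 16 aryl ether
Product: 19 (2R,4aS,7R,8aS)-7-acetyl-2-(4-bromo-2-chlorophenoxy)-2,4a-dimethyldecahydronaphthalene (acetyl equatorial/β), via secondary ozonide 17 (not isolated), via axial methyl ketone 18 (not isolated)
Conditions: O3, CH2Cl2, −78 °C (indicator endpoint); Me2S, −78 °C → rt; aqueous wash; then NaOMe (0.3 equiv), MeOH, rt, 16 h
Reagents that add atoms: ozone ([O-][O+]=O)
Why: Ozonolysis of the only alkene to the methyl ketone, then base-mediated thermodynamic epimerisation through the enolate moves the acetyl group from axial to equatorial (expected ≥9:1), with C7 dictated by the rigid trans-decalin.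

Step 8
Reactants: 19 equatorial methyl ketone
Product: 21 (2R,4aS,7R,8aS)-2-(4-bromo-2-chlorophenoxy)-7-(2-hydroxypropan-2-yl)-2,4a-dimethyldecahydronaphthalene, via bromomagnesium alkoxide 20 (not isolated)
Conditions: MeMgBr (3 equiv), THF, −20 → 0 °C; aq. NH4Cl
Reagents that add atoms: methylmagnesium bromide (C[Mg]Br)
Why: Grignard 1,2-addition to the methyl ketone gives the dimethyl carbinol; addition outpaces enolisation at low temperature, so C7 and the aryl halides are unaffected.

Step 9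
Reactants: 21 bromo chloro aryl ether; 22 allyltributylstannane
Product: 23 (2R,4aS,7R,8aS)-2-(4-allyl-2-chlorophenoxy)-7-(2-hydroxypropan-2-yl)-2,4a-dimethyldecahydronaphthalene
Conditions: allylSnBu3 (1.3 equiv), Pd(PPh3)4 (5 mol %), toluene, 100 °C, 12 h
Reagents that add atoms: allyltributylstannane 22 (C=CC[Sn](CCCC)(CCCC)CCCC)
Why: Stille cross-coupling, chemoselective for the unhindered C–Br bond over the hindered C–Cl bond, installs the allyl group para to the ether oxygen under neutral conditions that do not isomerise it.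

Step 10
Reactants: 23 aryl chloride; 24 [4-(allyloxy)phenyl]boronic acid
Product: 25 (2R,4aS,7R,8aS)-2-{[5-allyl-4'-(allyloxy)-[1,1'-biphenyl]-2-yl]oxy}-7-(2-hydroxypropan-2-yl)-2,4a-dimethyldecahydronaphthalene
Conditions: 24 (1.5 equiv), Pd(OAc)2 (3 mol %), SPhos (6 mol %), K3PO4 (3 equiv), toluene/H2O 10:1, 90 °C, 8 h
Reagents that add atoms: [4-(allyloxy)phenyl]boronic acid 24 (C=CCOc1ccc(cc1)B(O)O)
Why: Suzuki–Miyaura coupling of the hindered aryl chloride with a dialkylbiarylphosphine catalyst forms the biaryl bond and brings in the phenol oxygen already as its allyl ether.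

Step 11
Reactants: 25 allyl aryl ether
Product: 27 target (CNP0342687.1), via ortho-dienone 26 (not isolated)
Conditions: N,N-diethylaniline (degassed), 190 °C, sealed tube, 8 h
Reagents that add atoms: none
Why: Aromatic Claisen rearrangement ([3,3]-sigmatropic shift) through the ortho-dienone and tautomerisation forms the C3'–allyl bond and frees the phenol; the two ortho positions are equivalent, the para position is blocked, and no stereocentre is touched.

## Compound list

1 | (S)-(+)-carvone | CC1=CC[C@@H](CC1=O)C(C)=C | starting material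
2 | (2S,5S)-dihydrocarvone (trans major) | C[C@H]1CC[C@@H](CC1=O)C(C)=C | intermediate
3 | methyl vinyl ketone | C=CC(C)=O | starting material
4 | (2S,5S)-2-methyl-2-(3-oxobutyl)-5-(prop-1-en-2-yl)cyclohexan-1-one (not isolated) | CC(=O)CC[C@]1(C)CC[C@H](C(C)=C)CC1=O | intermediate
5 | (4aS,7S,8aS)-8a-hydroxy-4a-methyl-7-(prop-1-en-2-yl)octahydronaphthalen-2(1H)-one, cis-fused ketol (not isolated) | O=C1CC[C@]2(C)CC[C@H](C(C)=C)C[C@]2(O)C1 | intermediate
6 | (4aS,7S)-4a-methyl-7-(prop-1-en-2-yl)-4,4a,5,6,7,8-hexahydronaphthalen-2(3H)-one | O=C1CC[C@]2(C)CC[C@H](C(C)=C)CC2=C1 | intermediate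
7 | lithium (4aS,7S,8aS)-4a-methyl-7-(prop-1-en-2-yl)-3,4,4a,5,6,7,8,8a-octahydronaphthalen-2-olate (not isolated) | [Li+].[O-]C1CC[C@]2(C)CC[C@H](C(C)=C)C[C@H]2C=1 | intermediate
8 | (4aS,7S,8aS)-4a-methyl-7-(prop-1-en-2-yl)octahydronaphthalen-2(1H)-one (trans-fused) | O=C1CC[C@]2(C)CC[C@H](C(C)=C)C[C@H]2C1 | intermediate
9 | chloromagnesium alkoxide of 10 (not isolated) | Cl[Mg]O[C@]1(C)CC[C@]2(C)CC[C@H](C(C)=C)C[C@H]2C1 | intermediate
10 | (2R,4aS,7S,8aS)-2,4a-dimethyl-7-(prop-1-en-2-yl)decahydronaphthalen-2-ol | O[C@]1(C)CC[C@]2(C)CC[C@H](C(C)=C)C[C@H]2C1 | intermediate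
11 | 4-bromo-2-chloro-1-iodobenzene | Clc1cc(Br)ccc1I | starting material
12 | 1,3,5-trimethoxybenzene | COc1cc(OC)cc(OC)c1 | starting material
13 | 4-bromo-2-chloro-1-[hydroxy(tosyloxy)-λ3-iodanyl]benzene (not isolated) | Cc1ccc(cc1)S(=O)(=O)OI(O)c1ccc(Br)cc1Cl | intermediate
14 | (4-bromo-2-chlorophenyl)(2,4,6-trimethoxyphenyl)iodonium tosylate | COc1cc(OC)c([I+]c2ccc(Br)cc2Cl)c(OC)c1.Cc1ccc(cc1)S(=O)(=O)[O-] | intermediate
15 | sodium alkoxide of 10 (not isolated) | [Na+].[O-][C@]1(C)CC[C@]2(C)CC[C@H](C(C)=C)C[C@H]2C1 | intermediate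
16 | (2R,4aS,7S,8aS)-2-(4-bromo-2-chlorophenoxy)-2,4a-dimethyl-7-(prop-1-en-2-yl)decahydronaphthalene | Clc1cc(Br)ccc1O[C@]1(C)CC[C@]2(C)CC[C@H](C(C)=C)C[C@H]2C1 | intermediate
17 | secondary ozonide of 16 (3-methyl-1,2,4-trioxolan-3-yl at C7; not isolated) | Clc1cc(Br)ccc1O[C@]1(C)CC[C@]2(C)CC[C@H](C3(C)OCOO3)C[C@H]2C1 | intermediate
18 | (2R,4aS,7S,8aS)-7-acetyl-2-(4-bromo-2-chlorophenoxy)-2,4a-dimethyldecahydronaphthalene, axial acetyl (not isolated) | Clc1cc(Br)ccc1O[C@]1(C)CC[C@]2(C)CC[C@H](C(C)=O)C[C@H]2C1 | intermediate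
19 | (2R,4aS,7R,8aS)-7-acetyl-2-(4-bromo-2-chlorophenoxy)-2,4a-dimethyldecahydronaphthalene, equatorial acetyl | Clc1cc(Br)ccc1O[C@]1(C)CC[C@]2(C)CC[C@@H](C(C)=O)C[C@H]2C1 | intermediate
20 | bromomagnesium alkoxide of 21 (not isolated) | Clc1cc(Br)ccc1O[C@]1(C)CC[C@]2(C)CC[C@@H](C(C)(C)O[Mg]Br)C[C@H]2C1 | intermediate
21 | (2R,4aS,7R,8aS)-2-(4-bromo-2-chlorophenoxy)-7-(2-hydroxypropan-2-yl)-2,4a-dimethyldecahydronaphthalene | Clc1cc(Br)ccc1O[C@]1(C)CC[C@]2(C)CC[C@@H](C(C)(C)O)C[C@H]2C1 | intermediate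
22 | allyltributylstannane | C=CC[Sn](CCCC)(CCCC)CCCC | starting material
23 | (2R,4aS,7R,8aS)-2-(4-allyl-2-chlorophenoxy)-7-(2-hydroxypropan-2-yl)-2,4a-dimethyldecahydronaphthalene | C=CCc1ccc(O[C@]2(C)CC[C@]3(C)CC[C@@H](C(C)(C)O)C[C@H]3C2)c(Cl)c1 | intermediate
24 | [4-(allyloxy)phenyl]boronic acid | C=CCOc1ccc(cc1)B(O)O | starting material
25 | (2R,4aS,7R,8aS)-2-{[5-allyl-4'-(allyloxy)-[1,1'-biphenyl]-2-yl]oxy}-7-(2-hydroxypropan-2-yl)-2,4a-dimethyldecahydronaphthalene | C=CCc1ccc(O[C@]2(C)CC[C@]3(C)CC[C@@H](C(C)(C)O)C[C@H]3C2)c(-c2ccc(OCC=C)cc2)c1 | intermediate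
26 | 6-allyl-4-aryl-cyclohexa-2,4-dien-1-one (ortho-dienone of 25; not isolated) | C=CCc1ccc(O[C@]2(C)CC[C@]3(C)CC[C@@H](C(C)(C)O)C[C@H]3C2)c(C2=CC(CC=C)C(=O)C=C2)c1 | intermediate
27 | (2R,4aS,7R,8aS)-2-{[4'-hydroxy-3',5-di(prop-2-en-1-yl)-[1,1'-biphenyl]-2-yl]oxy}-7-(2-hydroxypropan-2-yl)-2,4a-dimethyldecahydronaphthalene | C=CCc1ccc(O[C@]2(C)CC[C@]3(C)CC[C@@H](C(C)(C)O)C[C@H]3C2)c(-c2ccc(O)c(CC=C)c2)c1 | target

## Step count and risks

Total: 11 steps. Longest linear sequence: 10 steps (1–4, then 6–11); step 5 is a one-step side branch.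

**Step 3 (ring-fusion selectivity).** The isopropenyl group of 6 ends up axial in the trans product, which erodes the usual preference for trans protonation, so cis-fused ketone may form. The fallback makes C7 equatorial before the reduction. It sets out from 6: ozonolysis (O3, CH2Cl2, −78 °C; Me2S) cleaves only the electron-rich isopropenyl group, and equilibration (TsOH or NaOMe) gives (4aS,7R)-7-acetyl-4a-methyl-4,4a,5,6,7,8-hexahydronaphthalen-2(3H)-one F1. Selective ketalisation of the saturated ketone (ethylene glycol, TsOH, benzene) gives the dioxolane enone F2. Li/NH3 reduction, now with an equatorial C7 group, gives the trans-decalone F3. Methyl ferrate addition as in step 4 gives the tertiary alcohol F4, and NaH with 14 as in step 6 gives the aryl ether F5. PPTS in wet acetone removes the dioxolane and the fallback comes back to the route at 19.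

**Step 6 (O-arylation of a hindered tertiary alkoxide).** Aryne formation from the iodonium salt or poor ligand coupling could lower the yield or give regioisomers. The fallback uses activated SNAr and then exchanges the activating group. It sets out from 10: KHMDS in THF at 0 °C with 3-chloro-4-fluoronitrobenzene gives (2R,4aS,7S,8aS)-2-(2-chloro-4-nitrophenoxy)-2,4a-dimethyl-7-(prop-1-en-2-yl)decahydronaphthalene F6. Fe/NH4Cl in EtOH/H2O reduces the nitro group to the aniline F7. A Sandmeyer bromination (t-BuONO, CuBr2, MeCN) then comes back to the route at 16.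

**Step 11 (thermal Claisen at 190 °C).** The tertiary alkyl aryl ether may eliminate once the acidic phenol appears, and the hindered Suzuki coupling in step 10 already exposes the O-allyl group to Pd(0). The fallback moves the sigmatropic step onto a robust fragment. Commercial allyl 4-bromophenyl ether is rearranged neat at 200 °C to 2-allyl-4-bromophenol F8, and Miyaura borylation (B2pin2, Pd(dppf)Cl2, KOAc, dioxane, 80 °C) gives 2-allyl-4-(4,4,5,5-tetramethyl-1,3,2-dioxaborolan-2-yl)phenol F9. The fallback sets out from 23: Suzuki coupling of 23 with F9 (Pd(OAc)2/SPhos, K3PO4, toluene/H2O, 90 °C) comes back to the route directly at 27, so the ether never sees more than 90 °C.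

## Further compounds

F1 | step 3 | (4aS,7R)-7-acetyl-4a-methyl-4,4a,5,6,7,8-hexahydronaphthalen-2(3H)-one | O=C1CC[C@]2(C)CC[C@@H](C(C)=O)CC2=C1
F2 | step 3 | (4aS,7R)-4a-methyl-7-(2-methyl-1,3-dioxolan-2-yl)-4,4a,5,6,7,8-hexahydronaphthalen-2(3H)-one | O=C1CC[C@]2(C)CC[C@@H](C3(C)OCCO3)CC2=C1
F3 | step 3 | (4aS,7R,8aS)-4a-methyl-7-(2-methyl-1,3-dioxolan-2-yl)octahydronaphthalen-2(1H)-one | O=C1CC[C@]2(C)CC[C@@H](C3(C)OCCO3)C[C@H]2C1
F4 | step 3 | (2R,4aS,7R,8aS)-2,4a-dimethyl-7-(2-methyl-1,3-dioxolan-2-yl)decahydronaphthalen-2-ol | O[C@]1(C)CC[C@]2(C)CC[C@@H](C3(C)OCCO3)C[C@H]2C1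
F5 | step 3 | (2R,4aS,7R,8aS)-2-(4-bromo-2-chlorophenoxy)-2,4a-dimethyl-7-(2-methyl-1,3-dioxolan-2-yl)decahydronaphthalene | Clc1cc(Br)ccc1O[C@]1(C)CC[C@]2(C)CC[C@@H](C3(C)OCCO3)C[C@H]2C1
F6 | step 6 | (2R,4aS,7S,8aS)-2-(2-chloro-4-nitrophenoxy)-2,4a-dimethyl-7-(prop-1-en-2-yl)decahydronaphthalene | [O-][N+](=O)c1ccc(O[C@]2(C)CC[C@]3(C)CC[C@H](C(C)=C)C[C@H]3C2)c(Cl)c1
F7 | step 6 | 3-chloro-4-{[(2R,4aS,7S,8aS)-2,4a-dimethyl-7-(prop-1-en-2-yl)decahydronaphthalen-2-yl]oxy}aniline | Nc1ccc(O[C@]2(C)CC[C@]3(C)CC[C@H](C(C)=C)C[C@H]3C2)c(Cl)c1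
F8 | step 11 | 2-allyl-4-bromophenol | Oc1ccc(Br)cc1CC=C
F9 | step 11 | 2-allyl-4-(4,4,5,5-tetramethyl-1,3,2-dioxaborolan-2-yl)phenol | Oc1ccc(cc1CC=C)B1OC(C)(C)C(C)(C)O1
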